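The pitfall in this flask is to read 4.00 equivalents of coupling partner as plenty. This note was for whoever took over the bench.

| flask | substrate | coupling partner | free catalyst | remark | time |
|---|---|---|---|---|---|
| Monday's | 0.42 M | 1.68 M | 11 mM | run made earlier |  |
| flask | 0.42 M | 1.68 M | 5.5 mM |  | 15 d |

Monday's run (percent of the substrate charged)

| time / h | product / % |
|---|---|
| 6.00 | 12 |
| 12.0 | 24 |
| 20.0 | 26 |
| 25.0 | 28 |
| 30.0 | 34 |
| 40.0 | 31 |

(readings scatter by 2 percentage points)

- at 15 d, what has stopped the reaction, if anything has (it is still moving / the coupling partner has run out first / all of the substrate has reacted / no working catalyst is left)
- how much product there is at 15 d, in percent of the substrate charged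

Monday's last two product readings stood at 34% and 31%, and those readings could not tell a dead catalyst from coupling partner lost elsewhere. I bet on the lost partner. From the mean of the last two readings I took the partner share, the molar product made per molar coupling partner charged: 8.12%. On that bet, with partner lost by a path that needs no catalyst, this flask, charged with Monday's substrate and partner but half the catalyst, would get about half that share, plus a late tail I could not size. I therefore expected about 16.2% product at 15 d, somewhat more with the tail, and the partner gone with substrate left over. I asked that nobody add substrate.

The forecast gave 16% and "no working catalyst is left", arguing "Neither reagent has run out, so the stall points to catalyst death". The flask gave 22.0% and "the coupling partner has run out first".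

    coupling partner + free catalyst → catalyst intermediate A (k = 5.00 M⁻¹ h⁻¹)
    substrate + catalyst intermediate A → catalyst intermediate B (k = 12.0 M⁻¹ h⁻¹)
    catalyst intermediate B → catalyst intermediate C (k = 9.00 h⁻¹)
    catalyst intermediate C → free catalyst + product (k = 6.60 h⁻¹)
    2 coupling partner → homo dimer (k = 0.390 M⁻¹ h⁻¹)

At the start of this flask, the path to homo dimer used coupling partner 48 times as fast as the path to catalyst intermediate A, and by 15.0 d this flask held 0% of its partner, the limiting reagent, with >99.9% of its catalyst free and 78.0% of its substrate left. Its partner share came to 5.50%, less than the share I read from Monday's readings but above half of it.

A neighbour flask differs from this one in holding 0.25 M substrate; if it keeps this flask's partner share, it should give 36.9% product. That neighbour flask gave 34.6%.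

(All runs are calculated with made-up constants, noise included.)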